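**Retrosynthetic overview**

1. Target 26 ⇒ hydrogenolysis of the protected dimer 25 ⇒ Lewis-acid C4–C8 coupling of the 4-alkoxy-epiafzelechin ether 16 (electrophile) with the epicatechin ether 24 (nucleophile).
2. The cis-flavan-3-ols 15 and 24 ⇒ dynamic kinetic resolution (transfer hydrogenation) of the racemic flavan-3-ones 14 and 23, which sets C2 and C3 together.
3. The flavan-3-ones ⇒ ring expansion (1,2-shift of C2, aldehyde → ketone) of the 2-aryl-2,3-dihydrobenzofuran-3-carbaldehydes 13 and 22, made from the 2-arylbenzofuran-3-carboxylates 11 and 20.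
4. 11 and 20 ⇒ C2–H arylation of one benzofuran ester 8 with the aryl bromides 10 and 19; 8 ⇒ salicylaldehyde 5 + ethyl diazoacetate 6; 5 ⇒ resorcinol 1.
5. Ring order: ring A (resorcinol) → five-membered O-ring → ring B attached → ring C by five-to-six ring expansion → union of the two flavans.

Abbreviations: Bn = benzyl; DMBn = 3,5-dimethylbenzyl; BnO and DMBnO are the corresponding ethers.

In steps 9 and 16 whichever enantiomer of the ruthenium catalyst gives the (2R,3R) alcohols is taken; a test reduction shows the sense.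

**Route**

Step 1
Reactants: 1 resorcinol
Product: 2 1,3-bis(DMBnO)benzene
Conditions: 3,5-dimethylbenzyl bromide (2.2 equiv), K2CO3, DMF, 60 °C
Reagents that add atoms: 3,5-dimethylbenzyl bromide, Cc1cc(C)cc(CBr)c1
Why: Williamson ether synthesis; the 3,5-dimethylbenzyl group is a hydrogenolysable benzyl-type ether that has no unhindered aromatic C–H, so the borylation of step 2 can only touch the resorcinol ring.

Step 2
Reactants: 2 1,3-bis(DMBnO)benzene
Product: 4 3,5-bis(DMBnO)phenol, via aryl pinacol boronate 3 (not isolated)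
Conditions: [Ir(OMe)(cod)]2 (1.5 mol %), 4,4′-di-tert-butyl-2,2′-bipyridine (3 mol %), B2pin2 (1.0 equiv), THF, 80 °C; then KHSO5 (as 2KHSO5·KHSO4·K2SO4), acetone–H2O, 0 °C → rt
Reagents that add atoms: bis(pinacolato)diboron, CC1(C)OB(OC1(C)C)B1OC(C)(C)C(C)(C)O1 (boron of 3); potassium peroxymonosulfate, [K+].[O-]S(=O)(=O)OO (oxygen of 4)
Why: Sterically controlled iridium-catalysed C–H borylation occurs at the only C–H flanked by two hydrogens (meta to both ethers), and oxidation of the boronate (aryl shift from boron to oxygen) gives the phloroglucinol-type phenol.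

Step 3
Reactants: 4 3,5-bis(DMBnO)phenol
Product: 5 2-hydroxy-4,6-bis(DMBnO)benzaldehyde
Conditions: MgCl2 (1.5 equiv), Et3N (3.75 equiv), (CH2O)n, MeCN, reflux; aq. HCl
Reagents that add atoms: paraformaldehyde (formaldehyde), C=O
Why: Magnesium-mediated ortho-formylation (Casnati–Skattebøl); the magnesium phenoxide delivers formaldehyde only to the ortho carbon (both ortho positions are equivalent) and a second formaldehyde oxidises the benzylic alkoxide.

Step 4
Reactants: 5 2-hydroxy-4,6-bis(DMBnO)benzaldehyde; 6 ethyl diazoacetate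
Product: 8 ethyl 4,6-bis(DMBnO)benzofuran-3-carboxylate, via hemiacetal 7 (not isolated)
Conditions: HBF4·OEt2 (10 mol %), CH2Cl2, rt; then p-TsOH·H2O (20 mol %), 40 °C
Reagents that add atoms: none
Why: Acid-catalysed addition of the diazo ester to the aldehyde with loss of N2 and 1,2-shift of the electron-rich aryl group (Roskamp-type homologation) gives the 3-hydroxy-2-arylacrylate, which closes to hemiacetal 7 and aromatises by dehydration.

Step 5
Reactants: 9 4-bromophenol
Product: 10 1-(benzyloxy)-4-bromobenzene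
Conditions: BnBr (1.1 equiv), K2CO3, acetone, reflux
Reagents that add atoms: benzyl bromide, BrCc1ccccc1
Why: Williamson ether synthesis.

Step 6
Reactants: 8 ethyl 4,6-bis(DMBnO)benzofuran-3-carboxylate; 10 1-(benzyloxy)-4-bromobenzene
Product: 11 ethyl 2-[4-(benzyloxy)phenyl]-4,6-bis(DMBnO)benzofuran-3-carboxylate
Conditions: Pd(OAc)2 (5 mol %), PCy3·HBF4 (10 mol %), PivOH (30 mol %), K2CO3 (1.5 equiv), DMA, 100 °C
Reagents that add atoms: none
Why: Palladium-catalysed direct C–H arylation (concerted metalation–deprotonation) at C2, the most acidic C–H of the benzofuran, which the 3-ester activates further.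

Step 7
Reactants: 11 ethyl 2-[4-(benzyloxy)phenyl]-4,6-bis(DMBnO)benzofuran-3-carboxylate
Product: 12 methyl (±)-trans-2-[4-(benzyloxy)phenyl]-4,6-bis(DMBnO)-2,3-dihydrobenzofuran-3-carboxylate
Conditions: Mg turnings (10 equiv), MeOH–THF (2:1), 0 °C → rt; aq. NH4Cl
Reagents that add atoms: methanol, CO
Why: Dissolving-metal (Mg/MeOH) conjugate reduction of the aryl-conjugated enoate with ester exchange to the methyl ester; the trans racemate forms under thermodynamic protonation and no stereocontrol is needed because C3 is lost in step 8 and C2 is reset in step 9.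

Step 8
Reactants: 12 methyl (±)-trans-2-[4-(benzyloxy)phenyl]-4,6-bis(DMBnO)-2,3-dihydrobenzofuran-3-carboxylate
Product: 14 (±)-2-[4-(benzyloxy)phenyl]-5,7-bis(DMBnO)chroman-3-one, via dihydrobenzofuran-3-carbaldehyde 13 (not isolated)
Conditions: iBu2AlH (DIBAL-H, 1.1 equiv), CH2Cl2, −78 °C; then BF3·OEt2 (2 equiv), 0.02 M, −78 → −20 °C; aq. NaHCO3
Reagents that add atoms: none
Why: Proposed new method: once iBu2AlH has brought the ester to the aldehyde level, BF3 activates the formyl group of 13 and the ring bond C3–C2 migrates to the formyl carbon (C2 is the only substituent at C3 whose shift leaves a cation that ring A can stabilise), which turns the five-membered into the six-membered ring and places the positive charge at the future C4 next to the 2,4,6-trioxygenated ring A, and a 1,2-hydride shift from the carbinol carbon then gives the ketone as the thermodynamic sink; this is the known Lewis-acid ring contraction of 3,4-epoxychromans to 2,3-dihydrobenzofuran-3-carbaldehydes run backwards and drained through the Meinwald hydride-shift exit of the same cation, the closest known reaction type being the acid-promoted aldehyde–ketone (Danilov) rearrangement, and no stereocontrol is asked of it.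

Step 9
Reactants: 14 (±)-2-[4-(benzyloxy)phenyl]-5,7-bis(DMBnO)chroman-3-one
Product: 15 (2R,3R)-2-[4-(benzyloxy)phenyl]-5,7-bis(DMBnO)chroman-3-ol
Conditions: RuCl(TsDPEN)(p-cymene) (2 mol %, of the handedness that delivers the (2R,3R) alcohol), HCO2H–Et3N (5:2), DMF, 40 °C
Reagents that add atoms: none
Why: Proposed new method: Noyori–Ikariya asymmetric transfer hydrogenation under dynamic kinetic resolution, in which C2 of the ketone (α to the carbonyl, benzylic and O-substituted) epimerises through the enol under HCO2H–Et3N faster than either enantiomer is reduced and the chiral Ru–H/N–H catalyst reduces the (2R)-ketone from the face anti to the aryl group, so that C2 and C3 are set together as the 2,3-cis (2R,3R) alcohol; the closest known reactions are the dynamic kinetic transfer hydrogenations of 2-arylcycloalkanones, α-aryloxy ketones and isoflavanones, and flavan-3-ones are a substrate class on which it has not been shown.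

Step 10
Reactants: 15 (2R,3R)-2-[4-(benzyloxy)phenyl]-5,7-bis(DMBnO)chroman-3-ol
Product: 16 (2R,3R,4S)-2-[4-(benzyloxy)phenyl]-5,7-bis(DMBnO)-4-(2-ethoxyethoxy)chroman-3-ol
Conditions: DDQ (2 equiv), 2-ethoxyethanol (5 equiv), CH2Cl2, rt
Reagents that add atoms: 2-ethoxyethanol, CCOCCO
Why: DDQ benzylic oxidation (hydride abstraction at C4 gives the cation stabilised by ring A, which the alcohol traps trans to the 3-OH); the C4 configuration is lost again in step 17.

Step 11
Reactants: 17 catechol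
Product: 18 1,2-bis(benzyloxy)benzene
Conditions: BnBr (2.2 equiv), K2CO3, DMF, 60 °C
Reagents that add atoms: benzyl bromide, BrCc1ccccc1
Why: Williamson ether synthesis.

Step 12
Reactants: 18 1,2-bis(benzyloxy)benzene
Product: 19 4-bromo-1,2-bis(benzyloxy)benzene
Conditions: NBS (1.05 equiv), MeCN, 0 °C → rt
Reagents that add atoms: N-bromosuccinimide, O=C1CCC(=O)N1Br
Why: Electrophilic aromatic bromination, para to one alkoxy group and meta to the other, as with veratrole.

Step 13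
Reactants: 8 ethyl 4,6-bis(DMBnO)benzofuran-3-carboxylate; 19 4-bromo-1,2-bis(benzyloxy)benzene
Product: 20 ethyl 2-[3,4-bis(benzyloxy)phenyl]-4,6-bis(DMBnO)benzofuran-3-carboxylate
Conditions: Pd(OAc)2 (5 mol %), PCy3·HBF4 (10 mol %), PivOH (30 mol %), K2CO3 (1.5 equiv), DMA, 100 °C
Reagents that add atoms: none
Why: Palladium-catalysed direct C–H arylation at C2 of the benzofuran, as in step 6.

Step 14
Reactants: 20 ethyl 2-[3,4-bis(benzyloxy)phenyl]-4,6-bis(DMBnO)benzofuran-3-carboxylate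
Product: 21 methyl (±)-trans-2-[3,4-bis(benzyloxy)phenyl]-4,6-bis(DMBnO)-2,3-dihydrobenzofuran-3-carboxylate
Conditions: Mg turnings (10 equiv), MeOH–THF (2:1), 0 °C → rt; aq. NH4Cl
Reagents that add atoms: methanol, CO
Why: Mg/MeOH conjugate reduction with ester exchange, as in step 7; the racemic trans ester suffices.

Step 15
Reactants: 21 methyl (±)-trans-2-[3,4-bis(benzyloxy)phenyl]-4,6-bis(DMBnO)-2,3-dihydrobenzofuran-3-carboxylate
Product: 23 (±)-2-[3,4-bis(benzyloxy)phenyl]-5,7-bis(DMBnO)chroman-3-one, via dihydrobenzofuran-3-carbaldehyde 22 (not isolated)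
Conditions: iBu2AlH (DIBAL-H, 1.1 equiv), CH2Cl2, −78 °C; then BF3·OEt2 (2 equiv), 0.02 M, −78 → −20 °C; aq. NaHCO3
Reagents that add atoms: none
Why: Proposed new method: as in step 8, the BF3-activated formyl group of 22 accepts the 1,2-shift of C2 from C3 (five- to six-membered ring), the resulting C4 cation is stabilised by ring A and a 1,2-hydride shift gives the more stable ketone; the closest known reaction type is the aldehyde–ketone (Danilov) rearrangement, and the sequence is the reverse of the known ring contraction of 3,4-epoxychromans joined to their Meinwald hydride-shift exit.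

Step 16
Reactants: 23 (±)-2-[3,4-bis(benzyloxy)phenyl]-5,7-bis(DMBnO)chroman-3-one
Product: 24 (2R,3R)-2-[3,4-bis(benzyloxy)phenyl]-5,7-bis(DMBnO)chroman-3-ol
Conditions: RuCl(TsDPEN)(p-cymene) (2 mol %, of the handedness that delivers the (2R,3R) alcohol), HCO2H–Et3N (5:2), DMF, 40 °C
Reagents that add atoms: none
Why: Proposed new method: as in step 9, C2 epimerises through the enol while the Noyori–Ikariya catalyst reduces one ketone enantiomer anti to the aryl group, giving the 2,3-cis (2R,3R) alcohol by dynamic kinetic resolution; the closest known cases are 2-arylcycloalkanones, α-aryloxy ketones and isoflavanones.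

Step 17
Reactants: 16 (2R,3R,4S)-2-[4-(benzyloxy)phenyl]-5,7-bis(DMBnO)-4-(2-ethoxyethoxy)chroman-3-ol; 24 (2R,3R)-2-[3,4-bis(benzyloxy)phenyl]-5,7-bis(DMBnO)chroman-3-ol
Product: 25 protected epiafzelechin-(4β→8)-epicatechin (three Bn and four DMBn ethers; both 3-OH free)
Conditions: Me3SiOTf (0.3 equiv), CH2Cl2, −78 °C; 24 in threefold excess (recovered)
Reagents that add atoms: none
Why: Lewis-acid ionisation of the 4-ether gives the flavan-4-yl cation, which C8 of 24 (the more nucleophilic ring-A position) attacks in a Friedel–Crafts reaction anti to the 3-OH of the 2,3-cis unit, setting C4 as 4β (3,4-trans, 4R); the excess of 24 suppresses oligomers.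

Step 18
Reactants: 25 protected epiafzelechin-(4β→8)-epicatechin
Product: 26 (−)-epiafzelechin-(4β→8)-(−)-epicatechin
Conditions: H2 (1 atm), Pd(OH)2/C, THF–MeOH–H2O (20:20:1), rt
Reagents that add atoms: none
Why: Hydrogenolysis of all seven benzyl-type aryl ethers under neutral conditions, which leaves the interflavan bond and the five stereocentres untouched.

**Compound list**

1 | resorcinol (benzene-1,3-diol) | Oc1cccc(O)c1 | starting material
2 | 1,3-bis[(3,5-dimethylbenzyl)oxy]benzene | Cc1cc(C)cc(COc2cccc(OCc3cc(C)cc(C)c3)c2)c1 | intermediate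
3 | 2-{3,5-bis[(3,5-dimethylbenzyl)oxy]phenyl}-4,4,5,5-tetramethyl-1,3,2-dioxaborolane (not isolated) | Cc1cc(C)cc(COc2cc(OCc3cc(C)cc(C)c3)cc(B3OC(C)(C)C(C)(C)O3)c2)c1 | intermediate
4 | 3,5-bis[(3,5-dimethylbenzyl)oxy]phenol | Cc1cc(C)cc(COc2cc(O)cc(OCc3cc(C)cc(C)c3)c2)c1 | intermediate
5 | 2-hydroxy-4,6-bis[(3,5-dimethylbenzyl)oxy]benzaldehyde | O=Cc1c(O)cc(OCc2cc(C)cc(C)c2)cc1OCc1cc(C)cc(C)c1 | intermediate
6 | ethyl diazoacetate | CCOC(=O)C=[N+]=[N-] | starting material
7 | ethyl 2-hydroxy-4,6-bis[(3,5-dimethylbenzyl)oxy]-2,3-dihydrobenzofuran-3-carboxylate (hemiacetal, isomer mixture, not isolated) | CCOC(=O)C1C(O)Oc2cc(OCc3cc(C)cc(C)c3)cc(OCc3cc(C)cc(C)c3)c21 | intermediate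
8 | ethyl 4,6-bis[(3,5-dimethylbenzyl)oxy]benzofuran-3-carboxylate | CCOC(=O)c1coc2cc(OCc3cc(C)cc(C)c3)cc(OCc3cc(C)cc(C)c3)c12 | intermediate
9 | 4-bromophenol | Oc1ccc(Br)cc1 | starting material
10 | 1-(benzyloxy)-4-bromobenzene | Brc1ccc(OCc2ccccc2)cc1 | intermediate
11 | ethyl 2-[4-(benzyloxy)phenyl]-4,6-bis[(3,5-dimethylbenzyl)oxy]benzofuran-3-carboxylate | CCOC(=O)c1c(-c2ccc(OCc3ccccc3)cc2)oc2cc(OCc3cc(C)cc(C)c3)cc(OCc3cc(C)cc(C)c3)c12 | intermediate
12 | methyl (±)-trans-2-[4-(benzyloxy)phenyl]-4,6-bis[(3,5-dimethylbenzyl)oxy]-2,3-dihydrobenzofuran-3-carboxylate (racemate, one enantiomer drawn) | COC(=O)[C@@H]1[C@@H](c2ccc(OCc3ccccc3)cc2)Oc2cc(OCc3cc(C)cc(C)c3)cc(OCc3cc(C)cc(C)c3)c21 | intermediate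
13 | (±)-2-[4-(benzyloxy)phenyl]-4,6-bis[(3,5-dimethylbenzyl)oxy]-2,3-dihydrobenzofuran-3-carbaldehyde (C3 epimers, not isolated) | O=CC1C(c2ccc(OCc3ccccc3)cc2)Oc2cc(OCc3cc(C)cc(C)c3)cc(OCc3cc(C)cc(C)c3)c21 | intermediate
14 | (±)-2-[4-(benzyloxy)phenyl]-5,7-bis[(3,5-dimethylbenzyl)oxy]chroman-3-one | O=C1Cc2c(OCc3cc(C)cc(C)c3)cc(OCc3cc(C)cc(C)c3)cc2OC1c1ccc(OCc2ccccc2)cc1 | intermediate
15 | (2R,3R)-2-[4-(benzyloxy)phenyl]-5,7-bis[(3,5-dimethylbenzyl)oxy]chroman-3-ol (protected epiafzelechin) | c1ccccc1COc1ccc([C@H]2Oc3cc(OCc4cc(C)cc(C)c4)cc(OCc4cc(C)cc(C)c4)c3C[C@H]2O)cc1 | intermediate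
16 | (2R,3R,4S)-2-[4-(benzyloxy)phenyl]-5,7-bis[(3,5-dimethylbenzyl)oxy]-4-(2-ethoxyethoxy)chroman-3-ol (4β-ether, 3,4-trans) | c1ccccc1COc1ccc([C@H]2Oc3cc(OCc4cc(C)cc(C)c4)cc(OCc4cc(C)cc(C)c4)c3[C@H](OCCOCC)[C@H]2O)cc1 | intermediate
17 | catechol (benzene-1,2-diol) | Oc1ccccc1O | starting material
18 | 1,2-bis(benzyloxy)benzene | c1ccc(COc2ccccc2OCc2ccccc2)cc1 | intermediate
19 | 4-bromo-1,2-bis(benzyloxy)benzene | Brc1ccc(OCc2ccccc2)c(OCc2ccccc2)c1 | intermediate
20 | ethyl 2-[3,4-bis(benzyloxy)phenyl]-4,6-bis[(3,5-dimethylbenzyl)oxy]benzofuran-3-carboxylate | CCOC(=O)c1c(-c2ccc(OCc3ccccc3)c(OCc3ccccc3)c2)oc2cc(OCc3cc(C)cc(C)c3)cc(OCc3cc(C)cc(C)c3)c12 | intermediate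
21 | methyl (±)-trans-2-[3,4-bis(benzyloxy)phenyl]-4,6-bis[(3,5-dimethylbenzyl)oxy]-2,3-dihydrobenzofuran-3-carboxylate (racemate, one enantiomer drawn) | COC(=O)[C@@H]1[C@@H](c2ccc(OCc3ccccc3)c(OCc3ccccc3)c2)Oc2cc(OCc3cc(C)cc(C)c3)cc(OCc3cc(C)cc(C)c3)c21 | intermediate
22 | (±)-2-[3,4-bis(benzyloxy)phenyl]-4,6-bis[(3,5-dimethylbenzyl)oxy]-2,3-dihydrobenzofuran-3-carbaldehyde (C3 epimers, not isolated) | O=CC1C(c2ccc(OCc3ccccc3)c(OCc3ccccc3)c2)Oc2cc(OCc3cc(C)cc(C)c3)cc(OCc3cc(C)cc(C)c3)c21 | intermediate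
23 | (±)-2-[3,4-bis(benzyloxy)phenyl]-5,7-bis[(3,5-dimethylbenzyl)oxy]chroman-3-one | O=C1Cc2c(OCc3cc(C)cc(C)c3)cc(OCc3cc(C)cc(C)c3)cc2OC1c1ccc(OCc2ccccc2)c(OCc2ccccc2)c1 | intermediate
24 | (2R,3R)-2-[3,4-bis(benzyloxy)phenyl]-5,7-bis[(3,5-dimethylbenzyl)oxy]chroman-3-ol (protected epicatechin) | Cc1cc(C)cc(COc2cc(OCc3cc(C)cc(C)c3)c3c(c2)O[C@H](c2ccc(OCc4ccccc4)c(OCc4ccccc4)c2)[C@H](O)C3)c1 | intermediate
25 | 4′-O-benzyl-5,7-bis-O-(3,5-dimethylbenzyl)-epiafzelechin-(4β→8)-3′,4′-di-O-benzyl-5,7-bis-O-(3,5-dimethylbenzyl)-epicatechin; upper unit (2R,3R,4R), lower unit (2R,3R) | c1ccccc1COc1ccc([C@H]2Oc3cc(OCc4cc(C)cc(C)c4)cc(OCc4cc(C)cc(C)c4)c3[C@H](c3c(OCc4cc(C)cc(C)c4)cc(OCc4cc(C)cc(C)c4)c4c3O[C@H](c3ccc(OCc5ccccc5)c(OCc5ccccc5)c3)[C@H](O)C4)[C@H]2O)cc1 | intermediate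
26 | (−)-epiafzelechin-(4β→8)-(−)-epicatechin; upper unit (2R,3R,4R), lower unit (2R,3R) | Oc1ccc([C@H]2Oc3cc(O)cc(O)c3[C@H](c3c(O)cc(O)c4c3O[C@H](c3ccc(O)c(O)c3)[C@H](O)C4)[C@H]2O)cc1 | target

**Step count and risks**

Total: 18 steps. Longest linear sequence: 11 steps (1, 2, 3, 4, 6, 7, 8, 9, 10, 17, 18).

The three steps most likely to fail are step 8, step 9 and step 4. Steps 15 and 16 repeat the transformations of steps 8 and 9.

Step 8 (new ring expansion). The cation may be intercepted by another electron-rich ring, or the aldehyde may not re-enter the cationic manifold. The fallback is known flavene chemistry that sets out from phenol 4 and bromide 10 and comes back at ketone 14. A Heck reaction of 10 with acrolein diethyl acetal (Pd(OAc)2, nBu4NOAc, K2CO3, KCl, DMF, 90 °C; then dilute HCl) gives (E)-3-[4-(benzyloxy)phenyl]prop-2-enal F1. Condensation of F1 with 4 (ethylenediammonium diacetate, toluene, reflux) gives the racemic flav-3-ene 2-[4-(benzyloxy)phenyl]-5,7-bis[(3,5-dimethylbenzyl)oxy]-2H-chromene F2. Hydroboration–oxidation (BH3·THF; NaOH, H2O2) gives (±)-trans-2-[4-(benzyloxy)phenyl]-5,7-bis[(3,5-dimethylbenzyl)oxy]chroman-3-ol F3. Dess–Martin oxidation of F3 then gives 14.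

Step 9 (new dynamic kinetic resolution on a flavan-3-one). Racemisation at C2 may be too slow, or the dr or ee too low. The fallback is reduction plus classical resolution; it sets out from ketone 14 and comes back at alcohol 15. Ketone 14 is reduced with LiBH(sBu)3 (THF, −78 °C), which is known to give 2,3-cis-flavan-3-ols. Without isolating anything, (S)-O-acetylmandeloyl chloride is added to give two diastereomeric esters. These are (2R,3R)-2-[4-(benzyloxy)phenyl]-5,7-bis[(3,5-dimethylbenzyl)oxy]chroman-3-yl (S)-2-acetoxy-2-phenylacetate F4 and its (2S,3S)-chromanyl diastereomer (2S,3S)-2-[4-(benzyloxy)phenyl]-5,7-bis[(3,5-dimethylbenzyl)oxy]chroman-3-yl (S)-2-acetoxy-2-phenylacetate F5. They are separated by chromatography, and methanolysis of F4 (K2CO3, MeOH) gives 15.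

Step 4 (acid-catalysed benzofuran formation on a strongly deactivated, acid-sensitive salicylaldehyde). The fallback builds the furan ring by C–H functionalisation instead; it sets out from phenol 4 and comes back at ester 8, bypassing 5. Oxa-Michael addition of 4 to ethyl propiolate (DABCO, CH2Cl2, rt) gives ethyl (E)-3-{3,5-bis[(3,5-dimethylbenzyl)oxy]phenoxy}acrylate F6. A dehydrogenative Heck (Fujiwara–Moritani) cyclisation with Pd(OAc)2 (10 mol %) and Cu(OAc)2 (2 equiv) in DMA at 100 °C under air then gives 8.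

**Further compounds**

F1 | step 8 | (E)-3-[4-(benzyloxy)phenyl]prop-2-enal | O=C/C=C/c1ccc(OCc2ccccc2)cc1
F2 | step 8 | (±)-2-[4-(benzyloxy)phenyl]-5,7-bis[(3,5-dimethylbenzyl)oxy]-2H-chromene | C1(c2ccc(OCc3ccccc3)cc2)C=Cc2c(OCc3cc(C)cc(C)c3)cc(OCc3cc(C)cc(C)c3)cc2O1
F3 | step 8 | (±)-trans-2-[4-(benzyloxy)phenyl]-5,7-bis[(3,5-dimethylbenzyl)oxy]chroman-3-ol (racemate, (2R,3S) enantiomer drawn) | c1ccccc1COc1ccc([C@H]2Oc3cc(OCc4cc(C)cc(C)c4)cc(OCc4cc(C)cc(C)c4)c3C[C@@H]2O)cc1
F4 | step 9 | (2R,3R)-2-[4-(benzyloxy)phenyl]-5,7-bis[(3,5-dimethylbenzyl)oxy]chroman-3-yl (S)-2-acetoxy-2-phenylacetate | c1ccccc1COc1ccc([C@H]2Oc3cc(OCc4cc(C)cc(C)c4)cc(OCc4cc(C)cc(C)c4)c3C[C@H]2OC(=O)[C@@H](OC(C)=O)c2ccccc2)cc1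
F5 | step 9 | (2S,3S)-2-[4-(benzyloxy)phenyl]-5,7-bis[(3,5-dimethylbenzyl)oxy]chroman-3-yl (S)-2-acetoxy-2-phenylacetate | c1ccccc1COc1ccc([C@@H]2Oc3cc(OCc4cc(C)cc(C)c4)cc(OCc4cc(C)cc(C)c4)c3C[C@@H]2OC(=O)[C@@H](OC(C)=O)c2ccccc2)cc1
F6 | step 4 | ethyl (E)-3-{3,5-bis[(3,5-dimethylbenzyl)oxy]phenoxy}acrylate | CCOC(=O)/C=C/Oc1cc(OCc2cc(C)cc(C)c2)cc(OCc2cc(C)cc(C)c2)c1
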